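A direct plan would oxidise 2,3-dimethoxyphenol to the quinone A1, build the 2-arylacrolein A2 from 2'-hydroxy-3',4'-dimethoxyacetophenone (benzylation, Wittig methylenation, SeO2 oxidation), unite A1 and A2 under a chiral triazolylidene carbene to the 3-aryl-dihydrocoumarin A3, reduce the lactone carbonyl to CH2 (benzyl-protected chroman A4) and hydrogenolyse the benzyl ether.
Its weakest points would be:
(a) the carbene-catalysed homoenolate addition to the quinone with enantioselective protonation and lactonisation: this C–C bond formation has no precedent, the quinone is itself an oxidant for the Breslow intermediate, and the only stereocentre (C3) would rest on a catalyst-controlled protonation between an aryl group and a carbonyl, where it can epimerise;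
(b) the build-up of A2 ending in the allylic oxidation with SeO2: three steps for one C–H oxidation, leading to an enal that dimerises and cannot be stored;
(c) the reduction of the lactone carbonyl to CH2 on late material: C3–H stays next to a carbonyl or lactol carbon, and ring opening or over-reduction would undo the ring closure already paid for.

Plan of the new route
Retrosynthetic cuts, in order: C5–C6 of ring A (6π closure of a dienylketene), O1–C2 (alkoxide alkylation), C4a–C8a (vinyllithium addition to a squarate carbonyl) and C3–C4 (auxiliary-controlled alkylation of an arylacetic imide).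
Enabling feature: C6(OH), C7(OMe), C8(OMe) and C8a(O1) of ring A are four adjacent oxygen-bearing carbons with the two methoxy carbons inside and the para pair O6/O1 outside, which is the atom pattern of dimethyl squarate; C5–H and C4a are the two carbons of a 1,1-disubstituted vinyl group.
Ring order: ring B is bought, ring C is closed next as a tetrahydropyran spiro-fused to the four-membered ring, and ring A is formed last, as the only ring made in the key step.
C3 is set on an open chain by an oxazolidinone auxiliary and after step 5 is never again α to a carbonyl, so nothing rests on a catalyst-controlled protonation. No quinone, no acrolein and no lactone reduction occur. The two squarate carbonyl oxygens end as O1 and the free 6-OH, so ring A needs no protecting group.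
Key step: step 9

Remark: target atoms are named by chroman numbering (O1, C2, C3, C4, C4a, C5 to C8, C8a; ring A = benzo ring, ring B = 3-aryl group, ring C = pyran ring). The carbinol or spiro carbon of 14 to 17 forms as both epimers, which does not matter because it ends as the sp2 carbon C8a.

Step 1
Reactants: 1 2'-hydroxy-3',4'-dimethoxyacetophenone
Product: 2 1-[3,4-dimethoxy-2-(methoxymethoxy)phenyl]ethan-1-one
Conditions: NaH, MOMCl, DMF, 0 °C to rt
Reagents that add atoms: chloromethyl methyl ether, COCCl
Why: Williamson-type O-alkylation of the sodium phenoxide (full deprotonation breaks the hydrogen bond to the acetyl group); the methoxymethyl acetal should withstand every basic, reducing and organolithium step that follows and keeps O2' from closing a dihydrobenzofuran onto C2 in step 8.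

Step 2
Reactants: 2 1-[3,4-dimethoxy-2-(methoxymethoxy)phenyl]ethan-1-one
Product: 4 [3,4-dimethoxy-2-(methoxymethoxy)phenyl]acetic acid, via thiomorpholide 3 (not isolated)
Conditions: S8, morpholine, 130 °C; then KOH, EtOH/H2O, reflux; cold 1 M HCl to pH 4
Reagents that add atoms: sulfur, S1SSSSSSS1 and morpholine, C1COCCN1 (atoms held only in 3); potassium hydroxide, [K+].[OH-] (both carboxyl oxygens of 4)
Why: Willgerodt–Kindler reaction (the carbonyl function moves to the chain end as thioamide 3) followed by alkaline hydrolysis, a standard passage from electron-rich acetophenones to arylacetic acids; amine, sulfur and hydroxide leave the acetal alone, and the acidification is kept cold and brief for its sake.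

Step 3
Reactants: 4 [3,4-dimethoxy-2-(methoxymethoxy)phenyl]acetic acid; 5 (4S)-4-benzyl-1,3-oxazolidin-2-one
Product: 7 (4S)-4-benzyl-3-{[3,4-dimethoxy-2-(methoxymethoxy)phenyl]acetyl}-1,3-oxazolidin-2-one, via mixed pivalic anhydride 6 (not isolated)
Conditions: PivCl, Et3N, THF, −20 °C; then 5, LiCl, −20 °C to rt
Reagents that add atoms: pivaloyl chloride, CC(C)(C)C(=O)Cl (atoms held only in 6)
Why: N-acylation of the oxazolidinone through the mixed pivalic anhydride under LiCl/Et3N activation, which attacks the less hindered arylacetyl carbonyl and needs no strong base that could turn the arylacetyl unit into a ketene.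

Step 4
Reactants: 7 (4S)-4-benzyl-3-{[3,4-dimethoxy-2-(methoxymethoxy)phenyl]acetyl}-1,3-oxazolidin-2-one; 8 2,3-dibromoprop-1-ene
Product: 10 (4S)-4-benzyl-3-{(2S)-4-bromo-2-[3,4-dimethoxy-2-(methoxymethoxy)phenyl]pent-4-enoyl}-1,3-oxazolidin-2-one, via sodium Z-enolate 9 (not isolated)
Conditions: NaN(SiMe3)2, THF, −78 °C; then 8 (3 equiv), −78 to −50 °C; AcOH, −78 °C
Reagents that add atoms: sodium bis(trimethylsilyl)amide, C[Si](C)(C)[N-][Si](C)(C)C.[Na+] (sodium held only in 9)
Why: Evans asymmetric alkylation: the chelated Z-enolate is attacked by the reactive allylic bromide on the face away from the benzyl group of the (4S)-auxiliary, which should set the future C3 as S (the same face as in the propionimide series; the descriptor is S here because aryl outranks the entering CH2), and the cold acetic acid quench guards the acidic α-aryl centre against equilibration.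

Step 5
Reactants: 10 (4S)-4-benzyl-3-{(2S)-4-bromo-2-[3,4-dimethoxy-2-(methoxymethoxy)phenyl]pent-4-enoyl}-1,3-oxazolidin-2-one
Product: 11 (2S)-4-bromo-2-[3,4-dimethoxy-2-(methoxymethoxy)phenyl]pent-4-en-1-ol
Conditions: LiBH4, H2O (1.1 equiv), Et2O, 0 °C
Reagents that add atoms: none
Why: Reductive cleavage of the imide at the exocyclic carbonyl by LiBH4/H2O, the standard removal of the auxiliary as a primary alcohol; the weakly basic hydride should leave the α-aryl centre, the vinyl bromide and the acetal untouched, and from here on C3 is no longer next to a carbonyl.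

Step 6
Reactants: 11 (2S)-4-bromo-2-[3,4-dimethoxy-2-(methoxymethoxy)phenyl]pent-4-en-1-ol; 12 dimethyl squarate (3,4-dimethoxycyclobut-3-ene-1,2-dione)
Product: 14 4-hydroxy-4-{(4S)-5-hydroxy-4-[3,4-dimethoxy-2-(methoxymethoxy)phenyl]pent-1-en-2-yl}-2,3-dimethoxycyclobut-2-en-1-one (both epimers at the carbinol carbon), via dilithio reagent 13 (not isolated)
Conditions: t-BuLi (3.1 equiv), THF/Et2O, −78 °C; then add to 12 (1.3 equiv), THF, −78 °C; aq NH4Cl, −78 °C
Reagents that add atoms: tert-butyllithium, [Li]C(C)(C)C (lithium held only in 13)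
Why: Bromine–lithium exchange on the vinyl bromide (one equivalent of t-BuLi forms the lithium alkoxide, two effect the exchange) and 1,2-addition of the alkenyllithium to one carbonyl of the squarate, the standard entry to 4-alkenyl-4-hydroxycyclobutenones; this forms the future C4a–C8a bond.

Step 7
Reactants: 14 4-hydroxy-4-{(4S)-5-hydroxy-4-[3,4-dimethoxy-2-(methoxymethoxy)phenyl]pent-1-en-2-yl}-2,3-dimethoxycyclobut-2-en-1-one
Product: 15 (2S)-2-[3,4-dimethoxy-2-(methoxymethoxy)phenyl]-4-(1-hydroxy-2,3-dimethoxy-4-oxocyclobut-2-en-1-yl)pent-4-en-1-yl 4-methylbenzenesulfonate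
Conditions: TsCl, Et3N, DMAP (cat.), CH2Cl2, 0 °C
Reagents that add atoms: 4-methylbenzenesulfonyl chloride, Cc1ccc(cc1)S(=O)(=O)Cl
Why: Selective DMAP-catalysed tosylation of the primary alcohol, the hindered tertiary α-ketol hydroxyl not reacting at 0 °C; the amine medium avoids the acid to which the hydroxycyclobutenone is sensitive.

Step 8
Reactants: 15 (2S)-2-[3,4-dimethoxy-2-(methoxymethoxy)phenyl]-4-(1-hydroxy-2,3-dimethoxy-4-oxocyclobut-2-en-1-yl)pent-4-en-1-yl 4-methylbenzenesulfonate
Product: 17 (7S)-7-[3,4-dimethoxy-2-(methoxymethoxy)phenyl]-2,3-dimethoxy-9-methylidene-5-oxaspiro[3.5]non-2-en-1-one (both epimers at the spiro carbon), via lithium alkoxide 16 (not isolated)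
Conditions: LiN(SiMe3)2 (1.05 equiv), THF/DMPU (5:1), −78 to 0 °C
Reagents that add atoms: lithium bis(trimethylsilyl)amide, C[Si](C)(C)[N-][Si](C)(C)C.[Li+] (lithium held only in 16)
Why: Intramolecular Williamson etherification (6-exo-tet): the tertiary lithium alkoxide, the same kind of species that forms in step 6 and is known to be O-alkylated by reactive electrophiles, should displace the primary tosylate and close ring C through the future O1–C2 bond, the acetal at O2' leaving no competing nucleophile; any alkoxide that opened the four-membered ring first would end as the C8a phenoxide beside the same tosylate and so as 20, the product of step 9.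

Step 9
Reactants: 17 (7S)-7-[3,4-dimethoxy-2-(methoxymethoxy)phenyl]-2,3-dimethoxy-9-methylidene-5-oxaspiro[3.5]non-2-en-1-one
Product: 20 (3S)-3-[3,4-dimethoxy-2-(methoxymethoxy)phenyl]-7,8-dimethoxy-3,4-dihydro-2H-chromen-6-ol, via dienylketene 18 (not isolated), via cyclohexadienone 19 (not isolated)
Conditions: degassed toluene (0.02 M), 110 °C, argon
Reagents that add atoms: none
Why: Heating should open the bond between the carbonyl carbon and the spiro carbon of the cyclobutenone in a conrotatory 4π electrocyclic ring opening in which the ring oxygen (O5 of 17) turns outward and the methylidene-bearing carbon inward, giving dienylketene 18 with its terminal CH2 beside the ketene carbon; a disrotatory 6π electrocyclisation then forms the C5–C6 bond and closes ring A as the cyclohexa-2,4-dienone 19, which tautomerises to phenol 20. The closest known reaction type is the thermal rearrangement of 4-alkenyl-4-hydroxy- and 4-alkenyl-4-alkoxycyclobutenones made from squaric esters into 2,3-dialkoxyhydroquinones and their monoethers, the squarate route to 2,3-dimethoxy-5-methylhydroquinone being the nearest case. Ring A is the only ring closed, by 6π electrocyclisation, and it arises on the finished ring C, whose six-membered frame holds the two exocyclic double bonds of 18 s-cis. No stereocentre is formed: C3–H is not α to a carbonyl or ketene at any stage and is carried through unchanged, and the uncontrolled spiro centre becomes the sp2 carbon C8a. The step needs only the right torquoselectivity, which the donor oxygen on the breaking bond secures (an unproductive opening would be reversible); regiochemistry is fixed because the vinyl group has a single terminus. The ketone oxygen thus appears as the free 6-OH, the spiro ether oxygen as O1 and the two squarate methoxy groups at C7 and C8.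

Step 10
Reactants: 20 (3S)-3-[3,4-dimethoxy-2-(methoxymethoxy)phenyl]-7,8-dimethoxy-3,4-dihydro-2H-chromen-6-ol
Product: 21 (3S)-3-(2-hydroxy-3,4-dimethoxyphenyl)-7,8-dimethoxy-3,4-dihydro-2H-chromen-6-ol (target)
Conditions: HCl (3 M aq), MeOH, 45 °C
Reagents that add atoms: none
Why: Acid-catalysed acetal exchange (methanolysis of the methoxymethyl ether) should free the 2'-OH; the aryl methyl ethers, the chroman ether and the remote C3 centre are inert to dilute acid, so the 3S configuration is carried into the target.

Compound list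
1 | 2'-hydroxy-3',4'-dimethoxyacetophenone | CC(=O)c1ccc(OC)c(OC)c1O | starting material
2 | 1-[3,4-dimethoxy-2-(methoxymethoxy)phenyl]ethan-1-one | CC(=O)c1ccc(OC)c(OC)c1OCOC | intermediate
3 | 2-[3,4-dimethoxy-2-(methoxymethoxy)phenyl]-1-(morpholin-4-yl)ethane-1-thione (thiomorpholide) | S=C(Cc1ccc(OC)c(OC)c1OCOC)N1CCOCC1 | intermediate
4 | [3,4-dimethoxy-2-(methoxymethoxy)phenyl]acetic acid | OC(=O)Cc1ccc(OC)c(OC)c1OCOC | intermediate
5 | (4S)-4-benzyl-1,3-oxazolidin-2-one | O=C1OC[C@H](Cc2ccccc2)N1 | starting material
6 | [3,4-dimethoxy-2-(methoxymethoxy)phenyl]acetic 2,2-dimethylpropanoic anhydride (mixed pivalic anhydride) | CC(C)(C)C(=O)OC(=O)Cc1ccc(OC)c(OC)c1OCOC | intermediate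
7 | (4S)-4-benzyl-3-{[3,4-dimethoxy-2-(methoxymethoxy)phenyl]acetyl}-1,3-oxazolidin-2-one | O=C1OC[C@H](Cc2ccccc2)N1C(=O)Cc3ccc(OC)c(OC)c3OCOC | intermediate
8 | 2,3-dibromoprop-1-ene | C=C(Br)CBr | starting material
9 | sodium (1Z)-1-[(4S)-4-benzyl-2-oxo-1,3-oxazolidin-3-yl]-2-[3,4-dimethoxy-2-(methoxymethoxy)phenyl]ethen-1-olate (sodium Z-enolate of 7) | O=C1OC[C@H](Cc2ccccc2)N1/C([O-])=C/c3ccc(OC)c(OC)c3OCOC.[Na+] | intermediate
10 | (4S)-4-benzyl-3-{(2S)-4-bromo-2-[3,4-dimethoxy-2-(methoxymethoxy)phenyl]pent-4-enoyl}-1,3-oxazolidin-2-one | O=C1OC[C@H](Cc2ccccc2)N1C(=O)[C@@H](CC(Br)=C)c3ccc(OC)c(OC)c3OCOC | intermediate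
11 | (2S)-4-bromo-2-[3,4-dimethoxy-2-(methoxymethoxy)phenyl]pent-4-en-1-ol | OC[C@@H](CC(Br)=C)c1ccc(OC)c(OC)c1OCOC | intermediate
12 | dimethyl squarate (3,4-dimethoxycyclobut-3-ene-1,2-dione) | COC1=C(OC)C(=O)C1=O | starting material
13 | lithium (2S)-2-[3,4-dimethoxy-2-(methoxymethoxy)phenyl]-4-lithiopent-4-en-1-olate (dilithio reagent) | [Li]OC[C@@H](CC([Li])=C)c1ccc(OC)c(OC)c1OCOC | intermediate
14 | 4-hydroxy-4-{(4S)-5-hydroxy-4-[3,4-dimethoxy-2-(methoxymethoxy)phenyl]pent-1-en-2-yl}-2,3-dimethoxycyclobut-2-en-1-one (both epimers at the carbinol carbon) | OC[C@@H](CC(=C)C1(O)C(OC)=C(OC)C1=O)c2ccc(OC)c(OC)c2OCOC | intermediate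
15 | (2S)-2-[3,4-dimethoxy-2-(methoxymethoxy)phenyl]-4-(1-hydroxy-2,3-dimethoxy-4-oxocyclobut-2-en-1-yl)pent-4-en-1-yl 4-methylbenzenesulfonate | Cc1ccc(cc1)S(=O)(=O)OC[C@@H](CC(=C)C2(O)C(OC)=C(OC)C2=O)c3ccc(OC)c(OC)c3OCOC | intermediate
16 | lithium alkoxide of 15 (lithium on the tertiary oxygen of the four-membered ring) | Cc1ccc(cc1)S(=O)(=O)OC[C@@H](CC(=C)C2(O[Li])C(OC)=C(OC)C2=O)c3ccc(OC)c(OC)c3OCOC | intermediate
17 | (7S)-7-[3,4-dimethoxy-2-(methoxymethoxy)phenyl]-2,3-dimethoxy-9-methylidene-5-oxaspiro[3.5]non-2-en-1-one (both epimers at the spiro carbon) | COC1=C(OC)C2(OC[C@@H](CC2=C)c3ccc(OC)c(OC)c3OCOC)C1=O | intermediate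
18 | 2,3-dimethoxy-3-{(5S)-5-[3,4-dimethoxy-2-(methoxymethoxy)phenyl]-3-methylideneoxan-2-ylidene}prop-1-en-1-one (dienylketene, ring oxygen trans to the ketene-bearing carbon) | O=C=C(OC)C(OC)=C1OC[C@@H](CC1=C)c2ccc(OC)c(OC)c2OCOC | intermediate
19 | (3S)-3-[3,4-dimethoxy-2-(methoxymethoxy)phenyl]-7,8-dimethoxy-3,4-dihydro-2H-chromen-6(5H)-one (cyclohexa-2,4-dienone tautomer of 20) | O=C1CC2=C(OC[C@@H](C2)c3ccc(OC)c(OC)c3OCOC)C(OC)=C1OC | intermediate
20 | (3S)-3-[3,4-dimethoxy-2-(methoxymethoxy)phenyl]-7,8-dimethoxy-3,4-dihydro-2H-chromen-6-ol | COc1ccc([C@H]2COc3c(cc(O)c(OC)c3OC)C2)c(OCOC)c1OC | intermediate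
21 | (3S)-3-(2-hydroxy-3,4-dimethoxyphenyl)-7,8-dimethoxy-3,4-dihydro-2H-chromen-6-ol | COc1ccc([C@H]2COc3c(cc(O)c(OC)c3OC)C2)c(O)c1OC | target

Total step count: 10
Longest linear sequence: 10 steps (1 to 21); 5, 8 and 12 are bought.

Steps most likely to fail

Step 8. The lithium alkoxide may open the four-membered ring (oxyanion-accelerated electrocyclic opening) before it has displaced the tosylate, or the tosylate may be lost by elimination. Fallback, from 15: the order of ring formation is reversed. Thermolysis of 15 itself (degassed toluene, 110 °C, 2,6-lutidine as acid scavenger), the free 4-hydroxy compound being the best precedented substrate for this benzannulation, would give the hydroquinone (2S)-3-(2,5-dihydroxy-3,4-dimethoxyphenyl)-2-[3,4-dimethoxy-2-(methoxymethoxy)phenyl]propyl 4-methylbenzenesulfonate F1. This is not isolated. Cs2CO3 in degassed DMF at 40 °C would then close ring C by phenoxide alkylation, for which only the oxygen on C8a can reach C2. This returns to the route at 20 and passes by 17.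

Step 6. Bromine–lithium exchange beside a lithium alkoxide may be incomplete, the aggregated dianion may add sluggishly, or the primary alkoxide may attack the ester positions of the squarate. Fallback, from 11: silylation (t-BuMe2SiCl, imidazole, DMF) would give tert-butyl({(2S)-4-bromo-2-[3,4-dimethoxy-2-(methoxymethoxy)phenyl]pent-4-en-1-yl}oxy)dimethylsilane F2. This needs only two equivalents of t-BuLi and would add to 12 as a monoanion to give 4-{(4S)-5-[(tert-butyldimethylsilyl)oxy]-4-[3,4-dimethoxy-2-(methoxymethoxy)phenyl]pent-1-en-2-yl}-4-hydroxy-2,3-dimethoxycyclobut-2-en-1-one F3. Buffered desilylation (Bu4NF, AcOH, THF, 0 °C) returns to the route at 14.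

Step 4. Proton exchange between the product imide and unreacted enolate at the acidic α-aryl centre may erode the diastereoselectivity, and the ortho substituent may slow the alkylation. Fallback, from 4: the auxiliary is given up for a resolution. Double deprotonation of 4 (LiN(i-Pr)2, 2.2 equiv, THF, −78 to 0 °C) and alkylation with 8 would give racemic 4-bromo-2-[3,4-dimethoxy-2-(methoxymethoxy)phenyl]pent-4-enoic acid F4. Fractional crystallisation of its salt with one enantiomer of 1-phenylethylamine (the amine enantiomer to be chosen by trial so that the S acid forms the less soluble salt) would give (2S)-4-bromo-2-[3,4-dimethoxy-2-(methoxymethoxy)phenyl]pent-4-enoic acid F5. Reduction with BH3·SMe2 in THF at 0 °C (the acid is reduced faster than the deactivated bromoalkene is hydroborated) returns to the route at 11.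

Further compounds
F1 | step 8 | (2S)-3-(2,5-dihydroxy-3,4-dimethoxyphenyl)-2-[3,4-dimethoxy-2-(methoxymethoxy)phenyl]propyl 4-methylbenzenesulfonate | Cc1ccc(cc1)S(=O)(=O)OC[C@@H](Cc2cc(O)c(OC)c(OC)c2O)c3ccc(OC)c(OC)c3OCOC
F2 | step 6 | tert-butyl({(2S)-4-bromo-2-[3,4-dimethoxy-2-(methoxymethoxy)phenyl]pent-4-en-1-yl}oxy)dimethylsilane | CC(C)(C)[Si](C)(C)OC[C@@H](CC(Br)=C)c1ccc(OC)c(OC)c1OCOC
F3 | step 6 | 4-{(4S)-5-[(tert-butyldimethylsilyl)oxy]-4-[3,4-dimethoxy-2-(methoxymethoxy)phenyl]pent-1-en-2-yl}-4-hydroxy-2,3-dimethoxycyclobut-2-en-1-one | CC(C)(C)[Si](C)(C)OC[C@@H](CC(=C)C1(O)C(OC)=C(OC)C1=O)c2ccc(OC)c(OC)c2OCOC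
F4 | step 4 | racemic 4-bromo-2-[3,4-dimethoxy-2-(methoxymethoxy)phenyl]pent-4-enoic acid | OC(=O)C(CC(Br)=C)c1ccc(OC)c(OC)c1OCOC
F5 | step 4 | (2S)-4-bromo-2-[3,4-dimethoxy-2-(methoxymethoxy)phenyl]pent-4-enoic acid | OC(=O)[C@@H](CC(Br)=C)c1ccc(OC)c(OC)c1OCOC
A1 | direct plan | 2,3-dimethoxy-1,4-benzoquinone | COC1=C(OC)C(=O)C=CC1=O
A2 | direct plan | 2-[2-(benzyloxy)-3,4-dimethoxyphenyl]prop-2-enal | C=C(C=O)c1ccc(OC)c(OC)c1OCc1ccccc1
A3 | direct plan | (3S)-3-[2-(benzyloxy)-3,4-dimethoxyphenyl]-6-hydroxy-7,8-dimethoxychroman-2-one | COc1ccc([C@H]2C(=O)Oc3c(cc(O)c(OC)c3OC)C2)c(OCc4ccccc4)c1OC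
A4 | direct plan | (3S)-3-[2-(benzyloxy)-3,4-dimethoxyphenyl]-7,8-dimethoxychroman-6-ol | COc1ccc([C@H]2COc3c(cc(O)c(OC)c3OC)C2)c(OCc4ccccc4)c1OC
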